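The runs were generated by integration for substances that don't exist, noise included.

Q is the limiting reagent. I follow its balance: each fraction of the charge is still Q, or is E, or has gone elsewhere. G is charged at twice the amount of Q.

| flask | Q | G | Z | time |
|---|---|---|---|---|
| midnight | 0.800 M | 1.60 M | 0.00800 M |  |
| winter | 0.480 M | 1.28 M | 0.00800 M |  |
| noon | 0.800 M | 2.40 M | 0.00800 M |  |
| dusk | 0.800 M | 1.60 M | 0.0120 M |  |
| summer | 0.800 M | 1.60 M | 0.0240 M | 5.2 h |

- midnight run (time / h: [E] / M): 0.87: 0.1002; 1.7: 0.1853; 2.6: 0.2736; 3.5: 0.3460; 4.3: 0.4028; 5.2: 0.4598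
- winter run (time / h: [E] / M): 0.87: 0.0828; 1.7: 0.1473; 2.6: 0.2138; 3.5: 0.2611; 4.3: 0.2960; 5.2: 0.3237
- noon run (time / h: [E] / M): 0.87: 0.1029; 1.7: 0.1892; 2.6: 0.2738; 3.5: 0.3454; 4.3: 0.4087; 5.2: 0.4595
- dusk run (time / h: [E] / M): 0.87: 0.1485; 1.7: 0.2722; 2.6: 0.3857; 3.5: 0.4811; 4.3: 0.5429; 5.2: 0.5877

(standard deviation of a reading: 0.002 M)

- reaction order in [Z] at the outset, round the charge of the midnight run, defined at two percent of the Q turned into E
- reaction order in [Q] at the outset, round the charge of the midnight run, defined at two percent of the Q turned into E (one fixed amount of E, the same in the runs compared)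
- E in the summer run at 5.2 h, as a share of the Q charged

- Overall: Q + G -> E, with Z as catalyst.
- Constant volume, constant temperature.
- Readings of a species count what is bound in complexes too.
- An order is taken over about fifteen percent of the charge, up and down.

I turn G first. If G pushed the rate, the noon run would pull ahead of the midnight run. Yet at the last reading they hold 57.4% and 57.5% of the charge. I turn Q next. A first-order flask would give the winter run 0.600 of the midnight rate, but the first readings stand at a ratio of 0.826. So Q counts weakly. Then I turn Z, from 1.00% of the charge at midnight to 1.50% at dusk. By hand that gives 1.50 times the rate, and the first readings give 1.48.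

So I try a clock: Z share times hours. The dusk run at 3.5 h and the midnight run at 5.2 h stand at nearly the same clock, 0.0525 h and 0.0520 h. Still, the dusk run holds 60.1% of the charge, more than the midnight run's 57.5%, and the midnight run has had 1.70 h longer. I read that gap as a leak: the share of the standing E lost per hour. The midnight curve bends, and by trapezoids over its readings its E averages 32.1% of the charge. I put the gap down to those extra hours at that mean, and it gives a leak of 0.0488 h⁻¹.

The summer run reaches the last dusk clock at 2.60 h. I let E climb straight until then and stay flat to 5.2 h, and I count the Q as turned by the end. The balance then leaves 84.0% as E.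

The forecast gives order 1.08 in Z, 0.3 in Q and 87%, above my figure: “Extrapolating those tails suggests a plateau near 85%, so I expect about 87%.”

The flask gives order 1.0 in Z, 0.31 in Q and 82.9%.

    Z + Q → ZQ (63.36 L mol⁻¹ h⁻¹)
    ZQ + G → E + Z (604.8 L mol⁻¹ h⁻¹)
    E → Qi (0.04896 h⁻¹)
    Z + Q ⇌ ZQ', settled at all times (2.910 L mol⁻¹)

At that level my leak of 0.0488 h⁻¹, as read from the runs, takes 0.0405 h⁻¹ of the charge at the end of the summer run. By the same reading, the winter run at its last reading sheds 0.0329 h⁻¹ of its own charge. The summer shortfall comes from the reaction of E to Qi. With that step taken away, the summer run holds 99.5% of the charge as E, not 82.9%, a difference of 17 percentage points.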